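**Retrosynthetic overview**
- The flavanone comes from an acyclic (S)-δ-hydroxy triketo ester, ArCH(OH)CH2CO-CH2CO-CH(prenyl)CO-CH2CO2Me, in one flask. The C ring closes first (O1–C8a, cyclodehydration to a dihydropyranone), then the A ring (C4a–C5, acylketene Claisen-type closure and aromatisation). The B ring is bought.
- The triketo ester comes from terminal Claisen acylation (C4–C4a) of the trianion of methyl 4-prenyl-3,5-dioxohexanoate with an (S)-β-hydroxy ester.
- The (S)-β-hydroxy ester comes from a catalytic asymmetric acetate Mukaiyama aldol on 4-methoxy-3-(3-methylbut-3-enyl)benzaldehyde; this sets C2, which is not touched again.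
- The aldehyde comes from a Negishi coupling on 3-bromo-4-methoxybenzaldehyde; the prenyl diketo ester from C4-prenylation of methyl 3,5-dioxohexanoate.

Assumption: methyl 3,5-dioxohexanoate is taken as a catalogue compound.
Assumption: the (S,S)-bisphosphoramide is taken to direct si-face addition to the aldehyde and give the (S)-carbinol; if the sense is the reverse, the (R,R)-catalyst is used.

**Step 1**
Reactants: 1 3-bromo-4-methoxybenzaldehyde; 2 4-bromo-2-methylbut-1-ene
Product: 4 4-methoxy-3-(3-methylbut-3-en-1-yl)benzaldehyde, via (3-methylbut-3-en-1-yl)zinc bromide 3 (not isolated)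
Conditions: 2, Zn dust, LiCl, THF, 50 °C; then 1, Pd(OAc)2 (2 mol%), SPhos (4 mol%), THF, 25 °C
Reagents that add atoms: none
Why: Negishi sp3–sp2 cross-coupling; the primary alkylzinc halide tolerates the aldehyde and couples with the ortho-alkoxy aryl bromide without isomerising the 1,1-disubstituted alkene.

**Step 2**
Reactants: 4 4-methoxy-3-(3-methylbut-3-en-1-yl)benzaldehyde; 5 1-(tert-butyldimethylsilyloxy)-1-methoxyethene
Product: 7 methyl (3S)-3-hydroxy-3-[4-methoxy-3-(3-methylbut-3-en-1-yl)phenyl]propanoate, via trichlorosilyl ether 6 (not isolated)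
Conditions: SiCl4 (1.1 equiv), (S,S)-BINAM-derived bisphosphoramide (2 mol%), i-Pr2NEt (10 mol%), CH2Cl2, −78 °C; then aq. NaHCO3
Reagents that add atoms: none
Why: Lewis-base-activated SiCl4 Mukaiyama acetate aldol; the chiral phosphoramide-bound silyl cation shields one aldehyde face, so the ketene acetal adds to the si face and sets the (S)-carbinol that becomes C2 of the flavanone.

**Step 3**
Reactants: 8 methyl 3,5-dioxohexanoate; 9 1-bromo-3-methylbut-2-ene
Product: 10 methyl 4-(3-methylbut-2-en-1-yl)-3,5-dioxohexanoate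
Conditions: NaH (1.0 equiv), THF, 0 °C; then 9 (1.0 equiv), 0 → 25 °C
Reagents that add atoms: none
Why: C-alkylation of a β-diketone monoanion; C4, between the two ketones, is the most acidic carbon and takes the soft allylic bromide, which places the prenyl group on the future C8.

**Step 4**
Reactants: 10 methyl 4-(3-methylbut-2-en-1-yl)-3,5-dioxohexanoate (2.5 equiv); 7 methyl (3S)-3-hydroxy-3-[4-methoxy-3-(3-methylbut-3-en-1-yl)phenyl]propanoate
Product: 12 methyl (9S)-9-hydroxy-9-[4-methoxy-3-(3-methylbut-3-en-1-yl)phenyl]-4-(3-methylbut-2-en-1-yl)-3,5,7-trioxononanoate, via trilithium trianion 11 (not isolated)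
Conditions: 10, LDA (commercial solution, 7.6 equiv), THF, 0 °C, 1 h; then 7, −78 → −20 °C; cold AcOH/NaOAc buffer (pH 5) quench; used after rapid filtration through silica
Reagents that add atoms: none
Why: Harris-type Claisen acylation of a 3,5-dioxo ester trianion at its terminal carbanion by a methyl ester; the β-hydroxyl of 7 sits as its lithium alkoxide (as in statin side-chain Claisen condensations), so the stereocentre is not touched, and the ester of 10 is protected as its enolate.

**Step 5**
Reactants: 12 methyl (9S)-9-hydroxy-9-[4-methoxy-3-(3-methylbut-3-en-1-yl)phenyl]-4-(3-methylbut-2-en-1-yl)-3,5,7-trioxononanoate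
Product: 15 (2S)-5,7-dihydroxy-2-[4-methoxy-3-(3-methylbut-3-en-1-yl)phenyl]-8-(3-methylbut-2-en-1-yl)-2,3-dihydro-4H-chromen-4-one, via dihydropyranone keto ester 13 (not isolated), via acylketene 14 (not isolated)
Conditions: PPTS (5 mol%), 4 Å MS, o-xylene, 50 °C, 2 h; then 145 °C, N2 sweep, 4 h
Reagents that add atoms: none
Why: Proposed new method: at 50 °C the δ-hydroxy-β-diketone unit cyclodehydrates to the 2,3-dihydro-4H-pyran-4-one (C ring), which fixes O1 on C8a next to the prenyl-bearing carbon and leaves C2 untouched; at 145 °C the β-keto methyl ester loses MeOH to an acylketene whose only six-ring partner is the nucleophilic enol-ether carbon C4a (C-acylation, or 6π closure of the dienylketene tautomer), and enolisation gives the phloroglucinol A ring; pyrone formation and the aldol (orsellinate) closure are shut off because the C8a oxygen is already the ring oxygen and the side chain is trans to C4 across the ring C=C; closest known reaction types are acid-catalysed cyclodehydration of δ-hydroxy-β-diketones, thermal acylketene generation from β-keto esters or dioxinones followed by aromatisation, Claisen cyclisation of 3,5,7-triketo esters to acylphloroglucinols and dienylketene electrocyclisation (Danheiser benzannulation).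

**Compound list**
1 | 3-bromo-4-methoxybenzaldehyde | COc1ccc(C=O)cc1Br | starting material
2 | 4-bromo-2-methylbut-1-ene | C=C(C)CCBr | starting material
3 | (3-methylbut-3-en-1-yl)zinc bromide | C=C(C)CC[Zn]Br | intermediate
4 | 4-methoxy-3-(3-methylbut-3-en-1-yl)benzaldehyde | C=C(C)CCc1cc(C=O)ccc1OC | intermediate
5 | 1-(tert-butyldimethylsilyloxy)-1-methoxyethene | C=C(OC)O[Si](C)(C)C(C)(C)C | starting material
6 | methyl (3S)-3-[4-methoxy-3-(3-methylbut-3-en-1-yl)phenyl]-3-(trichlorosilyloxy)propanoate | COC(=O)C[C@H](O[Si](Cl)(Cl)Cl)c1ccc(OC)c(CCC(C)=C)c1 | intermediate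
7 | methyl (3S)-3-hydroxy-3-[4-methoxy-3-(3-methylbut-3-en-1-yl)phenyl]propanoate | COC(=O)C[C@H](O)c1ccc(OC)c(CCC(C)=C)c1 | intermediate
8 | methyl 3,5-dioxohexanoate | COC(=O)CC(=O)CC(C)=O | starting material
9 | 1-bromo-3-methylbut-2-ene (prenyl bromide) | CC(C)=CCBr | starting material
10 | methyl 4-(3-methylbut-2-en-1-yl)-3,5-dioxohexanoate | COC(=O)CC(=O)C(CC=C(C)C)C(C)=O | intermediate
11 | trilithium salt of the 2,4,6-trianion of 10 | [Li+].[Li+].[Li+].COC(=O)[CH-]C(=O)[C-](CC=C(C)C)C(=O)[CH2-] | intermediate
12 | methyl (9S)-9-hydroxy-9-[4-methoxy-3-(3-methylbut-3-en-1-yl)phenyl]-4-(3-methylbut-2-en-1-yl)-3,5,7-trioxononanoate (C4 epimers; keto, enol and hemiketal tautomers) | COC(=O)CC(=O)C(CC=C(C)C)C(=O)CC(=O)C[C@H](O)c1ccc(OC)c(CCC(C)=C)c1 | intermediate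
13 | methyl 4-{(2S)-2-[4-methoxy-3-(3-methylbut-3-en-1-yl)phenyl]-4-oxo-3,4-dihydro-2H-pyran-6-yl}-7-methyl-3-oxooct-6-enoate | COC(=O)CC(=O)C(CC=C(C)C)C1=CC(=O)C[C@@H](c2ccc(OC)c(CCC(C)=C)c2)O1 | intermediate
14 | 4-{(2S)-2-[4-methoxy-3-(3-methylbut-3-en-1-yl)phenyl]-4-oxo-3,4-dihydro-2H-pyran-6-yl}-7-methylocta-1,6-diene-1,3-dione (acylketene) | O=C=CC(=O)C(CC=C(C)C)C1=CC(=O)C[C@@H](c2ccc(OC)c(CCC(C)=C)c2)O1 | intermediate
15 | (2S)-5,7-dihydroxy-2-[4-methoxy-3-(3-methylbut-3-en-1-yl)phenyl]-8-(3-methylbut-2-en-1-yl)-2,3-dihydro-4H-chromen-4-one (CNP0286775.1) | C=C(C)CCc1cc([C@@H]2CC(=O)c3c(O)cc(O)c(CC=C(C)C)c3O2)ccc1OC | target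

**Totals**
Total step count: 5. Longest linear sequence: 4 (steps 1, 2, 4, 5).

**Three steps most likely to fail**

Step 5 is the riskiest. The ketene may form too slowly, close poorly onto C4a, or the long heating may erode the ee. The fallback sets out from 12: stop after the PPTS stage and isolate the dihydropyranone keto ester 13. Treat it with TMSOTf/Et3N (CH2Cl2, 0 °C) to turn the β-keto ester arm into the bis(trimethylsilyl) dienyl ketene acetal F1. Warm this oxygenated hexatriene in toluene at 80 °C so that 6π-electrocyclisation and loss of methanol give the 5,7-bis(trimethylsilyl) ether of the flavanone F2. Remove the silyl groups with citric acid in MeOH; the fallback comes back to the route at 15.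

Step 4 is next. The polyanion can be quenched by proton transfer from the enolisable ester 7, and 12 is a sensitive polycarbonyl. The fallback sets out from 10 (with 4, bypassing 7): silylate 10 stepwise (Me3SiCl/Et3N, then LDA/Me3SiCl twice) to the 1,3,5-tris(trimethylsilyloxy)triene F3. Its terminal carbon adds to aldehyde 4 in a Ti(OiPr)4/(S)-BINOL-catalysed vinylogous Mukaiyama aldol, which also sets the carbinol centre. Mild acidic work-up removes the silyl groups and the fallback comes back to the route at 12.

Step 3 is third. O-alkylation, dialkylation or base-induced lactonisation of 8 to the pyrone can compete. The fallback sets out from 9: alkylate commercial pentane-2,4-dione with 9 (K2CO3, acetone) to 3-(3-methylbut-2-en-1-yl)pentane-2,4-dione F4. Form its 1,3-dianion with LDA and carboxylate the terminal methyl with dimethyl carbonate (terminal carboxylation of a β-diketone dianion). The fallback comes back to the route at 10.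

**Further compounds**
F1 | step 5 | (2S)-6-[1-methoxy-7-methyl-1,3-bis(trimethylsilyloxy)octa-1,3,6-trien-4-yl]-2-[4-methoxy-3-(3-methylbut-3-en-1-yl)phenyl]-2,3-dihydro-4H-pyran-4-one | COC(O[Si](C)(C)C)=CC(O[Si](C)(C)C)=C(CC=C(C)C)C1=CC(=O)C[C@@H](c2ccc(OC)c(CCC(C)=C)c2)O1
F2 | step 5 | (2S)-2-[4-methoxy-3-(3-methylbut-3-en-1-yl)phenyl]-8-(3-methylbut-2-en-1-yl)-5,7-bis(trimethylsilyloxy)-2,3-dihydro-4H-chromen-4-one | C=C(C)CCc1cc([C@@H]2CC(=O)c3c(O[Si](C)(C)C)cc(O[Si](C)(C)C)c(CC=C(C)C)c3O2)ccc1OC
F3 | step 4 | 1-methoxy-4-(3-methylbut-2-en-1-yl)-1,3,5-tris(trimethylsilyloxy)hexa-1,3,5-triene | C=C(O[Si](C)(C)C)C(CC=C(C)C)=C(O[Si](C)(C)C)C=C(OC)O[Si](C)(C)C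
F4 | step 3 | 3-(3-methylbut-2-en-1-yl)pentane-2,4-dione | CC(=O)C(CC=C(C)C)C(C)=O
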